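A dawn run that reads 230.6 mM of L at 29 h cannot be a run in which a steady catalyst makes L and L stays L, because its starting rate, carried forward under [X][Z], asks for more; here is the quick number you wanted, and my hunch differs from yours.

| flask | X | Z | J | time |
|---|---|---|---|---|
| winter | 300 mM | 600 mM | 9.00 mM |  |
| summer | 180 mM | 480 mM | 9.00 mM |  |
| spring | 900 mM | 600 mM | 9.00 mM |  |
| dawn | 300 mM | 600 mM | 13.0 mM |  |
| midnight | 900 mM | 1800 mM | 9.00 mM | 29 h |

| run | time / h | [L] / mM |
|---|---|---|
| winter run | 3.6 | 62.7 |
| winter run | 7.2 | 105.9 |
| winter run | 11 | 135.2 |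
| winter run | 14 | 157.4 |
| winter run | 18 | 172.6 |
| winter run | 22 | 184.0 |
| winter run | 25 | 192.5 |
| winter run | 29 | 199.0 |
| summer run | 3.6 | 32.9 |
| summer run | 7.2 | 55.6 |
| summer run | 11 | 72.3 |
| summer run | 14 | 87.1 |
| summer run | 18 | 95.9 |
| summer run | 22 | 102.2 |
| summer run | 25 | 107.1 |
| summer run | 29 | 114.2 |
| spring run | 3.6 | 169.4 |
| spring run | 7.2 | 265.4 |
| spring run | 11 | 331.1 |
| spring run | 14 | 362.5 |
| spring run | 18 | 394.6 |
| spring run | 22 | 410.1 |
| spring run | 25 | 417.3 |
| spring run | 29 | 425.6 |
| dawn run | 3.6 | 108.0 |
| dawn run | 7.2 | 164.9 |
| dawn run | 11 | 197.6 |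
| dawn run | 14 | 214.1 |
| dawn run | 18 | 225.9 |
| dawn run | 22 | 231.4 |
| dawn run | 25 | 234.1 |
| dawn run | 29 | 230.6 |

(readings scatter by 2 mM)

* the exponent of [X] in the starting rate at the charge of the winter run (at the point where two percent of the X have become L) (one fixed amount of L, the same in the runs compared)
* the exponent of [J] in the starting rate at the charge of the winter run (at the point where two percent of the X have become L)
* L in the midnight run at 29 h, as a share of the X charged

- Overall: X + Z -> L, with J as catalyst.
- Constant volume, constant temperature.
- An order is taken over about fifteen percent of the charge, up and down.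

I take each starting rate from a parabola through the origin and the first two readings of a run, which gives 20.1 mM h⁻¹ in winter, 37.1 mM h⁻¹ in dawn, 57.3 mM h⁻¹ in spring and 10.6 mM h⁻¹ in summer. Spring over winter gives a rate ratio of 2.85 for 900 mM of X against 300 mM at equal [Z], which I read as an order of 0.954, and dawn over winter gives 1.85, which I read as an order of 1.66 in [J]. The summer starting rate, 10.6 mM h⁻¹, sits close to the 9.66 mM h⁻¹ that first order in [X] and in [Z] predicts from winter.

So I count lifetimes of X, its charge over its starting rate: 14.9 h in winter and 8.09 h in dawn. Both flasks charge Z at twice X, which makes X the limiting reagent, and the share of X left is then one over (2 times e to the power n, less one), where n is the lifetimes elapsed divided by 2. Dawn has passed 3.58 lifetimes, so it should have made 273 mM, and the reading falls short of that by 42.4 mM. The last two dawn readings slip from 234.1 mM to 230.6 mM, which is thin against a scatter of 2 mM, but a dead catalyst stops L without lowering it, so I book the gap as L slowly going away. Taking the 11 h reading as the mean L of the run, I get 136 h for the L present divided by the L lost per hour, and that is the lifetime of L.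

Midnight has the [J] of winter and 1800 mM of Z against 600 mM, so its X lifetime is 4.97 h, and it makes 875 mM by 29 h. Most of that L is born within about one X lifetime, so it ages for 24.0 h, and I commit to 81.5% of the X charged. The forecast gives orders of 1 and 1.7 and a yield of 90%, on the ground that it “looks like catalyst death”, so we part by 8.5 percentage points.

    2 J ⇌ J2, settled at all times (29.50 L mol⁻¹)
    J2 + X + Z → L + J2 (133.6 L² mol⁻² h⁻¹)
    J + Ze → Ju
    L → Xi (0.009036 h⁻¹)

The simulation gives 79.3%, with orders of 1.0 and 2.0. The fit with the true steps forecasts 80.1% for midnight and the power-law fit 99.0%. At 79.3% the midnight run holds 713 mM of L at 29 h, which the step L → Xi of the scheme is taking away at 6.45 mM h⁻¹. In winter my count of X lifetimes gives 230 mM made by 29 h, and taking off the loss at my dawn reading of the lifetime of L, 136 h, with the 11 h reading as mean L, leaves 201 mM against a reading of 199.0 mM.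

The numbers in the tables are simulated for substances that don't exist.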